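The constants were drawn at random within sensible limits; what happens was integrated by code.

**Two questions.** Two questions stand on this flask, in which a precatalyst releases an enzyme that serves both the starting material and a second substrate.

starting material 10 mM; second substrate 5.00 mM; precatalyst 1.4 µM

    starting material + enzyme ⇌ complex A (K1 = 230 M⁻¹, k1 = 2.0 × 10⁶ M⁻¹ s⁻¹)
    second substrate + complex A → spent catalyst (k2 = 6.1 M⁻¹ s⁻¹)
    complex B → enzyme + second product (k3 = 190 s⁻¹)
    precatalyst → enzyme (k4 = 0.19 s⁻¹)
    complex A → enzyme + target (k5 = 1800 s⁻¹)
    second substrate + enzyme ⇌ complex B (K6 = 320 M⁻¹, k6 = 8.5 × 10⁶ M⁻¹ s⁻¹)

1. the form that holds most of the catalyst when 50% of the starting material are converted (enzyme / complex A / complex B / spent catalyst / precatalyst)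
2. its share of the catalyst then

**The clash.** Complex B reacts ten times slower than complex A. Yet per unit of its own substrate the round puts just 1.67 times as much catalyst in complex B as in complex A.

**Times clear it.** Complex A falls apart in 0.115 ms and reacts in 0.556 ms. Complex B falls apart in 0.0376 ms and reacts in 5.26 ms. So each complex falls apart sooner than it reacts. Take the Michaelis constant K_B: both ways out of complex B over the way in, the [second substrate] at which complex B equals free enzyme, 3.15 mM. For complex A it is K_A = 5.25 mM. While a complex is made as fast as it is used, [complex]/[enzyme] is [substrate]/K, its load.

**At half conversion.** Take the moment when 50% of the starting material is converted. Each substrate goes in proportion to its concentration times turnover constant over K. The ratio of these weights, second substrate to starting material, is 0.176, and [second substrate] follows [starting material] to that power, which puts it at about 4.43 mM. The loads are 0.953 for complex A and 1.41 for complex B, so complex B holds 41.9% of the working catalyst.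

**Off the round.** Midway to that moment, complex A holds about 35.6% of the working catalyst. Adding the precatalyst's lag of 5.26 s, you reckon 50% conversion at about 10.8 s. By then, on this reckoning, about 12.7% is still precatalyst and about 5.36% is spent catalyst. Your answer: complex B, with 34.3%.

**The forecast.** It names complex B at 34%, placing complex B “ahead of free enzyme and complex A”.

**The flask.** The simulation gives complex B at 33.6%. At 0.173 min complex B was made 1.00 times as fast as it was used up. Carry K_B on to 0.250 min, when the second substrate stands at 79.5% of its charge, or 3.97 mM. Dividing by 3.15 mM gives a load of 1.26. The flask then holds 39.1% of the catalyst as complex B and 31.0% as enzyme, a ratio of 1.26.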